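5 questions stand here, and the number I carry through them is a power of time.

* the best flask by amount of target, in percent of the starting material charged; "all alike" if 1.5 percentage points covers them all (amber / grey / violet / red / all alike)
* amount of target at the end, in percent of the starting material charged, amber
* amount of target at the end, in percent of the starting material charged, grey
* amount of target at the end, in percent of the starting material charged, violet
* amount of target at the end, in percent of the starting material charged, red

| setting | eta | delta | gamma | amber | grey | violet | red |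
|---|---|---|---|---|---|---|---|
| starting material | 0.15 M | 0.15 M | 0.15 M | 0.15 M | 0.15 M | 0.15 M | 0.15 M |
| second substrate | 0.50 equiv | 0.75 equiv | 1 equiv | 1.00 equiv | 1.00 equiv | 1.00 equiv | 1.00 equiv |
| precatalyst | 0.41 mol% | 0.41 mol% | 0.61 mol% | 0.41 mol% | 0.41 mol% | 0.41 mol% | 0.41 mol% |
| temperature | 78 °C | 105 °C | 78 °C | 115 °C |  | 65 °C | 90 °C |
| remark | run made earlier | run made earlier | run made earlier |  | at 65 °C until 3.0 h, from then on at 115 °C |  |  |
| time |  |  |  | 4.0 h | 4.0 h | 4.0 h | 4.0 h |

- eta (time / h: target / %): 1.33: 2; 2.00: 3; 2.50: 0; 4.00: 2; 6.00: 5; 10.0: 10; 15.0: 16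
- delta (time / h: target / %): 0.500: 1; 1.00: 4; 1.50: 12; 2.00: 22; 2.50: 27; 3.00: 32; 4.00: 51
- gamma (time / h: target / %): 1.33: 1; 4.00: 0; 6.00: 2; 10.0: 5; 15.0: 17

(readings scatter by 2 percentage points)

I work with the fraction of starting material left, and call its negative logarithm the loss, the ordinate of a first-order plot. Delta gives two readings well above the scatter:

at 2.00 h: left 78.0%, loss 0.248
at 4.00 h: left 49.0%, loss 0.713

Two extreme flasks can be solved in the head. In the steady flask the free catalyst stands at its full amount from the start, the decay is pseudo-first-order, and the loss grows with time to the power one. In the waking flask the free catalyst grows in step with time, so the loss grows with time squared. Delta's readings lie between them, because their loss grows faster than in proportion to time: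

n = ln(loss ratio) / ln(time ratio) = 1.52

This n is the power of time that the loss follows, and it carries the scatter of the readings.

For temperature, eta needs 15.0 h for 16% and delta has passed that at 2.00 h. I therefore take their clocks to differ by about 7.50 across that gap, as a constant factor per degree, and I neglect the differences in second substrate between these runs and the asked flasks. Amber's clock then runs 2.11 times delta's. That puts amber's target between the steady 77.8% and the waking 95.8%. My reckoning, with grey counted by its hot hours:

amber: loss 2.22, target 89.1%
red: loss 0.130, target 12.2%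
violet: loss 0.00760, target 0.757%
grey: loss 0.269, target 23.6%

The forecast gives 75% for amber, 15% for grey, 0.5% for violet and 6% for red, so it also names amber best, though its amber lies below mine, and it reasons: “The second substrate therefore seems to tie up the catalyst until it is consumed, perhaps alongside slow precatalyst activation.”

Amber gives 80.6%, grey 17.3%, violet 0.0823% and red 6.82%, so amber is best.

    starting material + free catalyst ⇌ catalyst intermediate A (K = 1360 M⁻¹, k = 0.265 M⁻¹ s⁻¹, Ea = 45.0 kJ mol⁻¹, ΔH = −6.00 kJ mol⁻¹)
    catalyst intermediate A → free catalyst + target (k = 0.355 s⁻¹, Ea = 85.0 kJ mol⁻¹)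
    second substrate + free catalyst ⇌ catalyst intermediate B (K = 520 M⁻¹, k = 0.136 M⁻¹ s⁻¹, Ea = 50.0 kJ mol⁻¹, ΔH = 21.0 kJ mol⁻¹)
    catalyst intermediate B → free catalyst + second product (k = 0.0100 s⁻¹, Ea = 87.0 kJ mol⁻¹)
    precatalyst → free catalyst (k = 1.37 × 10⁻⁵ s⁻¹, Ea = 116 kJ mol⁻¹)
    2 free catalyst ⇌ resting dimer (K = 5020 M⁻¹, k = 0.191 M⁻¹ s⁻¹, Ea = 57.0 kJ mol⁻¹, ΔH = −21.0 kJ mol⁻¹)
    (constants at 90 °C)

At 3.00 h, grey still held 99.1% of its catalyst as precatalyst. Amber's result means a loss of 1.64. Grey read at 6.0 h has had 3.00 h hot, so n gives it a loss of 1.06, or 65.4% target. That flask holds 66.9%.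

The data come from a simulation for an exercise, and the scatter is random.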